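Slowness was my first suspicion in this flask: L has to come across from E in the second phase while D, in the first, is already pairing with itself.

D 0.20 M; E 2.00 equiv; time 2.5 min; volume of the second phase over the first 0.25

    L ⇌ E, rate k1*([L] - [E]/K1) per volume of the first phase (K1 = 31, k1 = 0.225 s⁻¹)
    D + L → D.L (k2 = 1.50 M⁻¹ s⁻¹)
    2 D → D2 (k3 = 0.0847 M⁻¹ s⁻¹)
    D + D.L → D.D.L (k4 = 0.0626 M⁻¹ s⁻¹)

- in percentages every species weighs as the D in it: one D2 or D.D.L counts as two
- a step written with two of one species runs at k times the square of its concentration and takes two of it each time
- in the second phase: E; everything else is in the first
- charges count per volume of the first phase; a concentration in a rate is the amount of a species over the volume of its own phase; every rate counts per litre of the first phase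
- run time (flask): 2.5 min

- how much D.L there is at 2.5 min, in percent of the D charged
- the change that raises the amount of D.L at 2.5 min, in percent of the D charged most ("none" if none brings more than 2 percentage points) (Friday's / Wednesday's / none)
- amount of D.L at 2.5 min, in percent of the D charged, after Wednesday's

- Friday's: doubling the amount of E, all else as stated
- Wednesday's: doubling the transfer coefficient of step 1, all else as stated

**The ceiling.** I counted every amount as a fraction of the D charged. If the passage stood at rest with the whole of E present, L would stand at 25.8 % of the charge: this is the ceiling of L, the equivalents of E divided by the partition ratio and by the volume ratio.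

**The curve.** D.L started flat, with no L yet present. L became steady within about 1.90 s, and I took that fast step as steady from then on (a quasi-steady state). This put L at 11.1 % of the charge. D.L then climbed at 0.0332 s⁻¹, while pairing took D at 0.0339 s⁻¹, so the two began about equal. Pairing fades with the square of D and capture with D itself, so capture led from there. With capture and pairing taking D together and L held steady, I reckoned D to halve in 12.1 s, which is shorter than the run of 2.5 min, so the curve bends early and runs flat. Holding L steady, I found 68.9 % of D passing through capture, before the attack of D on D.L takes its part.

**The choice.** Friday's change doubles the ceiling and starts L at 22.1 %. Wednesday's keeps the ceiling and starts L at 15.5 %, which is lower, so I chose Friday's.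

**The forecast.** It gave 57 % (range 53 % to 61 %), Friday's, and 62 % after Wednesday's (range 58 % to 66 %). Its words were: “Doubling E doubles L at every moment, which beats Wednesday's change, since L is higher throughout.” Its first figure is D.L itself, whereas mine counts D through capture.

**The result.** The flask gave 57.2 %, Friday's with 14 percentage points against 4.2 points, and 61.4 % after Wednesday's. At 0.225 min L was made 1.08 times as fast as it was used. At 2.50 min, with D down to 0.0293 %, the ceiling times the 60.7 % of E left gives 0.0313 M, and L stood at 0.0313 M. The neighbour flask with 0.34 M of D has the same ceiling, and its 62.7 % of E left gives 0.0550 M, where its L stood at 0.0550 M.

The numbers of this flask are assumed, and the outcome is calculated.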